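## Structural features

The target is a diaryl ether with no other ring and no stereocentre: two benzene rings are joined by one oxygen between C1 of ring A and C1' of ring B, so there are no neighbouring stereocentres to relate. Ring A, numbered from its ether carbon, carries OMe at C2 and Br at C4 and C6; ring B carries OH at C2' and Br at C4' and C6'. The two rings therefore have the same pattern and differ only in methyl against hydrogen on oxygen. The molecule is the mono-methyl ether of a symmetrical bisphenol, and telling the two oxygens apart is a real task. Both ether carbons are flanked by an oxygen substituent and a bromine, so the C–O–C bridge is tetra-ortho-substituted and a late coupling of two finished rings would be hindered. The four aryl C–Br bonds are the fragile groups: they rule out catalytic hydrogenation, organolithium reagents and zerovalent palladium or nickel, and a free phenol is easily over-brominated. The real difficulty is positional: on each ring the bromines lie ortho and para to the bridging oxygen but meta to the second oxygen, and on ring A an anisole oxygen would send bromine to C3 and C5 instead. The plan exploits two features of ring A. The unit O–C1–C2(O)–C3 is the masked form of an α-aryloxy methyl ketone (OCH2–C(=O)–CH3), so C4–C5–C6 can come from a three-carbon dialdehyde. C5, para to C2 and lying between C4 and C6, can carry a nitrogen that later directs both bromines and is then removed.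

## Logic of the disconnections

15 from 13 (through 14). The bond in question is O–C(isopropyl) on the C2' oxygen of ring B; backwards, that oxygen is capped with a secondary alkyl group. The reason is the near-symmetry of the target: the ring A oxygen ends as methyl ether, so the ring B oxygen needs a cap that differs from methyl and survives base, electrophilic bromine and diazotisation. The gain is that no free phenol is present while bromine and nitrosating agents are used. The demand is a dealkylation that takes the secondary ether and leaves the methyl ether, the diaryl ether and four C–Br bonds.

13 from 11 (through 12). Backwards, a nitrogen is attached to C5 of ring A (C5–N bond). C5 is the only carbon ortho to both C4 and C6, so an amino group there makes the bromine pattern of ring A the natural outcome of electrophilic substitution. The gain is that 13, whose ring A pattern cannot be reached by direct bromination, is traced to a compound whose pattern can. The demand is a reductive deamination of a weakly basic, doubly ortho-brominated amine without exchange of the ortho bromines and without loss of the acid-sensitive alkyl ether.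

11 from 10. The C4–Br and C6–Br bonds are cut. Both carbons are ortho to the amino group, whose para position (C2) is blocked by methoxy. The gain is a ring A free of halogen. The demand is that exactly two bromines enter ring A, that C3 is left alone, and that ring B, already carrying two bromines, stays inert.

10 from 9, and 9 from 8. The amine is traced to a nitro group and the O–CH3 bond on the C2 oxygen is cut. A nitrophenol is what a ring synthesis can deliver directly, and methylation before reduction avoids an oxidation-prone 4-aminophenol. The gain is that 8 is a plain 2-aryloxy-4-nitrophenol. The demand is a nitro reduction that spares C–Br bonds, hence a dissolving metal and not catalytic hydrogenation.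

8 from 4 and 6 (through 7). Ring A is opened at C1–C6 and C3–C4. Each of these bonds joins a carbon next to the oxygen-bearing C2 to a carbon next to the nitro-bearing C5. They are the two bonds of a double aldol condensation between a ketone (C1–C2–C3) and a 2-nitro-1,3-dialdehyde (C4–C5–C6). The gain is large: ring A disappears, its hindered aryl–oxygen bond is never made by coupling (it becomes the O–CH2 bond of 4), and the position of nitrogen is fixed by construction. The demand is that both α-carbons of 4 condense, that cross-condensation beats self-condensation, and that 6 lasts in aqueous base.

4 from 2 and 3. The O–CH2 bond is cut (ether synthesis from a phenoxide and a primary halide). This replaces a hindered diaryl ether formation by an alkylation. The gain is two simple pieces, one of them commercial. The demand is O-alkylation of a hindered, rather acidic phenol before the halo ketone is consumed by base.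

2 from 1. The C4'–Br and C6'–Br bonds are cut; they are para and ortho to the free hydroxyl of 1, so here the pattern is matched. The gain is a cheap commercial catechol monoether. The demand is that the hydroxyl out-directs the alkoxy group, so the bromination is run on the free phenol.

6 from 5. The C–N bond of the nitro group is cut and the lost carboxyl carbon is restored. The free dialdehyde cannot be stored, whereas its sodium salt is available in one operation from a four-carbon dibromo aldehyde acid and nitrite. The gain is a commercial starting material. The demand is control of an exothermic, gas-evolving reaction and careful handling of a salt that is sensitive when dry.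

## Other disconnections considered

Alternative 1: The cut goes through ring B at C6'–C1' and C3'–C2'. In the forward direction 3,5-dibromo-2H-pyran-2-one A1 and the aryloxyethynyl pinacol boronate A2 would be heated. A (4+2) cycloaddition followed by decarboxylative cycloreversion would give aryl boronate A3, whose C–B bond would then be oxidised to the phenol.
- In its favour: both bromines of ring B arrive with A1 in the correct 1,3-relation. Ring A enters complete with its methoxy group. No protecting group is needed and only one step follows the key step.
- Against it: A2 is at once an ynol ether and an alkynyl boronate, a hydrolytically sensitive class. The usual access (dichlorovinyl ether, double dehydrohalogenation with an alkyllithium, borylation) collides with the two aryl bromides through bromine–lithium exchange. The cycloaddition needs heat. Its regiochemistry requires the oxygen-bearing alkyne carbon to bond to C3 of A1 against the influence of the boron substituent, and nothing in the substrate secures that.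
- Comparison: on structure both plans build one ring from acyclic material. On mechanism the pericyclic route has a regiochemical alternative, whereas the double aldol closure has none. On convergence and on step economy after the key step the alternative is the better plan, and it would be shorter overall if A2 could be made. The judgement turns on that one reagent.

Alternative 2: The cut goes through ring B at C3'–C4' and C5'–C6'. In the forward direction diene A4 (a 1-methoxy-3-silyloxybutadiene carrying the finished ring A as aryloxy group at C2) would add (E)-2-nitrovinyl phenyl sulfone A5. Base-induced elimination of the methoxy and phenylsulfonyl groups would aromatise the adduct to silyl ether A6.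
- In its favour: the push–pull pairing controls the regiochemistry strongly. The nucleophilic CH2 terminus of A4 bonds to the sulfonyl-bearing carbon, so nitro ends up para to the silyloxy group. Ring A enters with its methoxy group in place, so no methylation is needed. The silyl ether would be removed by fluoride, which is milder and more selective than a Lewis acid dealkylation; on that point the alternative is the better one.
- Against it: A4 has to be made from the corresponding aryloxyacetone in at least two further steps and is moisture-sensitive and crowded at C2. A5 needs its own preparation. After A6 the same nitrogen sequence (reduction, double ortho-bromination, deamination) remains, now with a silyl ether that has to survive diazotisation in acid.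
- Comparison: on structure the two plans are equal, since both use a nitrogen para to the ring oxygen as the control element. On mechanism a concerted cycloaddition with substituent-controlled regiochemistry stands against a stepwise condensation with no regiochemical choice; both should be reliable in that respect. On step economy the alternative saves the methylation but adds the preparation of A4 and A5, and should end about two steps longer.

Alternative 3: The cuts are C4–Br and C6–Br of ring A, with two nitro groups serving first as activators for ether formation. In the forward direction compound 2 would displace chloride from 2-chloro-1-methoxy-3,5-dinitrobenzene A7 (SNAr) to give dinitro ether A8. Reduction would give diamine A9. Bis-diazotisation and copper-mediated bromide transfer (double Sandmeyer reaction) would give A10, which is identical with compound 13 and is finished by the same last step.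
- In its favour: the doubly activated SNAr copes well with a tetra-ortho-substituted ether. Every reaction is of a standard type. The nitrogens are used twice. The route is roughly half as long. On step economy and on the robustness of the C–O bond formation the alternative is the better plan.
- Against it: A9 is a meta-phenylenediamine. Its mono-diazonium ion can couple with still-undiazotised, highly activated diamine unless the diazotisation is run by inverse addition into nitrosylsulfuric acid. The aryl radical formed at C6, next to the diaryl ether oxygen, can attack ring B (Pschorr-type closure to a dibenzofuran) or be reduced. Both diazonium groups of one molecule have to be converted cleanly.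
- Comparison: on structure the two plans meet at the same penultimate compound, so the end-game is equal. On mechanism the chosen plan needs a single diazonium group and removes it by reduction, where hydrogen transfer is the wanted event; here halogen transfer has to win twice against that same pathway.

Key step: step 4

Assumption: compound 6 is taken as the monohydrate of the sodium salt, made only on the scale needed, kept moist and handled behind a shield, because the dry salt is sensitive to impact and heat.

## Steps

Step 1
Reactants: 1 2-isopropoxyphenol
Product: 2 2,4-dibromo-6-isopropoxyphenol
Conditions: NBS (2.05 equiv), i-Pr2NH (0.1 equiv), CH2Cl2, 0 °C to rt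
Reagents that add atoms: N-bromosuccinimide, O=C1CCC(=O)N1Br
Why: Electrophilic aromatic bromination of a free phenol; the hydroxyl, hydrogen-bonded to the amine and its N-bromo derivative, is the strongest director, so bromine should enter ortho (C6) and then para (C4) to it, while the positions favoured by the isopropoxy group are meta to OH. NBS releases no HBr, so the isopropyl ether is not endangered.

Step 2
Reactants: 2 2,4-dibromo-6-isopropoxyphenol; 3 chloroacetone
Product: 4 1-(2,4-dibromo-6-isopropoxyphenoxy)propan-2-one
Conditions: K2CO3 (1.5 equiv), KI (cat.), acetone, reflux
Reagents that add atoms: none
Why: Williamson ether synthesis: the phenoxide of 2, made acidic by its two bromines, displaces chloride from the primary α-halo ketone, an excellent SN2 electrophile, and iodide catalysis helps the hindered oxygen. Carbonate in acetone is mild enough to limit self-condensation of 3.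

Step 3
Reactants: 5 mucobromic acid
Product: 6 sodium nitromalonaldehyde monohydrate
Conditions: NaNO2 (3.5 equiv), H2O/EtOH, 50–55 °C; then 0 °C; recrystallised from aqueous EtOH, kept moist
Reagents that add atoms: sodium nitrite, [Na+].[O-]N=O; water, O
Why: Known preparation of the salt: nitrite replaces a vinylic bromide by addition–elimination, the carboxyl group is lost as CO2 and the second bromide is hydrolysed, leaving the stabilised anion of the nitro dialdehyde, which crystallises as its sodium salt. Slow addition and temperature control keep the exothermic, gas-evolving reaction in hand.

Step 4
Reactants: 4 1-(2,4-dibromo-6-isopropoxyphenoxy)propan-2-one; 6 sodium nitromalonaldehyde monohydrate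
Product: 8 2-(2,4-dibromo-6-isopropoxyphenoxy)-4-nitrophenol, via sodium nitrophenolate 7 (not isolated)
Conditions: 6 (1.2 equiv), NaOH (1.0 equiv, 1 M aq.), EtOH/H2O, 0 °C to rt, 3–5 d; then HCl (aq.) to pH 2
Reagents that add atoms: none
Why: The reaction type is the known condensation of a ketone having two enolisable α-carbons with the sodium salt of nitromalonaldehyde to give a 4-nitrophenol, applied here to an α-aryloxy methyl ketone. In dilute hydroxide each α-carbon of 4 (OCH2 and CH3) is deprotonated in turn and its enolate adds to one formyl group of 6, water being lost after each addition (two aldol condensations, in either order). The second addition is the ring closure, a 6-(enolendo)-exo-trig aldol addition that completes the C1–C6 and C3–C4 pair of bonds; dehydration gives a cyclohexadienone that tautomerises irreversibly to phenolate 7, and acid liberates 8. No stereocentre is formed, because all six ring carbons end up sp2. Regiochemistry needs no control: the carbonyl carbon becomes C2, its two neighbours become C1 (aryloxy) and C3, and the nitro-bearing carbon of 6 can only become C5, para to the new hydroxyl. The selectivity that is needed is cross- over self-condensation, and it is secured because 6 has no enolisable hydrogen, offers the only strongly electrophilic carbonyl groups present, is used in slight excess, and the final aromatisation pulls the equilibria forward. Aqueous ethanol keeps the lipophilic ketone in solution, and low temperature with dilute base limits hydroxide attack on 6 and loss of the dibromophenoxide from 4.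

Step 5
Reactants: 8 2-(2,4-dibromo-6-isopropoxyphenoxy)-4-nitrophenol
Product: 9 1,5-dibromo-3-isopropoxy-2-(2-methoxy-5-nitrophenoxy)benzene
Conditions: MeI (1.5 equiv), K2CO3, acetone, reflux
Reagents that add atoms: iodomethane, CI
Why: Williamson O-methylation of an acidic 4-nitrophenol, which has no other nucleophilic site. The methyl ether is the permanent group of ring A and is installed before the amine is unmasked, so that no 4-aminophenol is ever present.

Step 6
Reactants: 9 1,5-dibromo-3-isopropoxy-2-(2-methoxy-5-nitrophenoxy)benzene
Product: 10 3-(2,4-dibromo-6-isopropoxyphenoxy)-4-methoxyaniline
Conditions: Fe powder (5 equiv), AcOH/EtOH, 70 °C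
Reagents that add atoms: none
Why: Béchamp-type reduction: electron transfer from iron in acetic acid takes the nitro group to the amine through the nitroso and hydroxylamine stages. Aryl bromides and both ethers are inert under these conditions, which is the reason for avoiding H2 over palladium.

Step 7
Reactants: 10 3-(2,4-dibromo-6-isopropoxyphenoxy)-4-methoxyaniline
Product: 11 2,6-dibromo-3-(2,4-dibromo-6-isopropoxyphenoxy)-4-methoxyaniline
Conditions: NBS (2.05 equiv), MeCN, −10 °C to rt, dark
Reagents that add atoms: N-bromosuccinimide, O=C1CCC(=O)N1Br
Why: Electrophilic aromatic bromination directed by the amino group: its para position (C2) is blocked by methoxy, so both bromines should go ortho, to C4 (also para to the bridging oxygen) and C6 (also ortho to it). C3 is activated by methoxy alone and ring B is deactivated by two bromines, so exact stoichiometry at low temperature should stop at 11.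

Step 8
Reactants: 11 2,6-dibromo-3-(2,4-dibromo-6-isopropoxyphenoxy)-4-methoxyaniline
Product: 13 1,5-dibromo-2-(2,4-dibromo-6-methoxyphenoxy)-3-isopropoxybenzene, via arenediazonium hydrogensulfate 12 (not isolated)
Conditions: NaNO2 (1.3 equiv), conc. H2SO4, AcOH, 5–15 °C; then H3PO2 (50% aq., 10 equiv), 0 °C to rt
Reagents that add atoms: none
Why: Diazotisation of the weakly basic amine with nitrosylsulfuric acid gives 12, which H3PO2 reduces in a radical chain (the aryl radical takes hydrogen from a P–H bond) with loss of N2, a standard hydrodediazoniation. Sulfuric acid is used instead of hydrochloric acid to exclude chloride, which could displace a bromine ortho to the diazonium group, and the two ortho bromines shield the diazonium ion from azo coupling.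

Step 9
Reactants: 13 1,5-dibromo-2-(2,4-dibromo-6-methoxyphenoxy)-3-isopropoxybenzene
Product: 15 3,5-dibromo-2-(2,4-dibromo-6-methoxyphenoxy)phenol (target), via aryloxydichloroborane 14 (not isolated)
Conditions: BCl3 (2.5 equiv, 1 M in CH2Cl2), CH2Cl2, −20 to 0 °C; then H2O
Reagents that add atoms: none
Why: Lewis acid dealkylation: BCl3 binds the ether oxygen and the secondary isopropyl group leaves as 2-chloropropane through a cation-like transition state, whereas a methyl ether can only be cleaved by slower SN2 attack at carbon. At or below 0 °C the methyl ether, the diaryl ether and the C–Br bonds should persist, and water hydrolyses 14 to the phenol.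

## Compound list

1 | 2-isopropoxyphenol | CC(C)Oc1ccccc1O | starting material
2 | 2,4-dibromo-6-isopropoxyphenol | CC(C)Oc1cc(Br)cc(Br)c1O | intermediate
3 | chloroacetone | CC(=O)CCl | starting material
4 | 1-(2,4-dibromo-6-isopropoxyphenoxy)propan-2-one | CC(=O)COc1c(OC(C)C)cc(Br)cc1Br | intermediate
5 | mucobromic acid, (Z)-2,3-dibromo-4-oxobut-2-enoic acid | O=C/C(Br)=C(Br)\C(=O)O | starting material
6 | sodium nitromalonaldehyde monohydrate (sodium salt of 2-nitropropanedial) | [Na+].O=C[C-](C=O)[N+](=O)[O-].O | intermediate
7 | sodium 2-(2,4-dibromo-6-isopropoxyphenoxy)-4-nitrophenolate | CC(C)Oc1cc(Br)cc(Br)c1Oc1cc([N+](=O)[O-])ccc1[O-].[Na+] | intermediate (not isolated)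
8 | 2-(2,4-dibromo-6-isopropoxyphenoxy)-4-nitrophenol | CC(C)Oc1cc(Br)cc(Br)c1Oc1cc([N+](=O)[O-])ccc1O | intermediate
9 | 1,5-dibromo-3-isopropoxy-2-(2-methoxy-5-nitrophenoxy)benzene | COc1ccc([N+](=O)[O-])cc1Oc1c(OC(C)C)cc(Br)cc1Br | intermediate
10 | 3-(2,4-dibromo-6-isopropoxyphenoxy)-4-methoxyaniline | COc1ccc(N)cc1Oc1c(OC(C)C)cc(Br)cc1Br | intermediate
11 | 2,6-dibromo-3-(2,4-dibromo-6-isopropoxyphenoxy)-4-methoxyaniline | COc1cc(Br)c(N)c(Br)c1Oc1c(OC(C)C)cc(Br)cc1Br | intermediate
12 | 2,6-dibromo-3-(2,4-dibromo-6-isopropoxyphenoxy)-4-methoxybenzenediazonium hydrogensulfate | COc1cc(Br)c([N+]#N)c(Br)c1Oc1c(OC(C)C)cc(Br)cc1Br.OS(=O)(=O)[O-] | intermediate (not isolated)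
13 | 1,5-dibromo-2-(2,4-dibromo-6-methoxyphenoxy)-3-isopropoxybenzene | COc1cc(Br)cc(Br)c1Oc1c(OC(C)C)cc(Br)cc1Br | intermediate
14 | dichloro[3,5-dibromo-2-(2,4-dibromo-6-methoxyphenoxy)phenoxy]borane | COc1cc(Br)cc(Br)c1Oc1c(OB(Cl)Cl)cc(Br)cc1Br | intermediate (not isolated)
15 | 3,5-dibromo-2-(2,4-dibromo-6-methoxyphenoxy)phenol | COc1cc(Br)cc(Br)c1Oc1c(O)cc(Br)cc1Br | target

## Step count and least certain steps

Total number of steps: 9. Longest linear sequence: 8 steps (steps 1, 2, 4, 5, 6, 7, 8 and 9); step 3 is a one-step branch that supplies compound 6.

Step 4 (key step). What is most likely to go wrong is that the double condensation is overtaken by side processes: base-induced self-condensation of the ketone, loss of its dibromophenoxide, or hydroxide attack on the dialdehyde salt with loss of a formyl group. The reaction may also stall after the first condensation, because the second enolisation has to occur in an intermediate that is already an anion and the ketone is poorly soluble in water. The fallback does not build ring A but couples it. Compound 2 is O-arylated with (2-methoxy-5-nitrophenyl)boronic acid F1 in a Chan–Lam coupling (Cu(OAc)2, pyridine, 4 Å molecular sieves, CH2Cl2, air, rt), which tolerates aryl bromides. This sets out from compound 2 and comes back to the route at compound 9, after which steps 6 to 9 are unchanged. The coupling of a doubly ortho-substituted phenol is expected to be slow, which is why it is the reserve and not the plan.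

Step 8. What is most likely to go wrong is incomplete diazotisation of a weakly basic amine flanked by two bromines, together with partial loss of the isopropyl group in the strong acid that such an amine requires. The fallback reverses the order of the last two operations. Compound 11 is first dealkylated with BCl3 under the conditions of step 9 to 2-(3-amino-2,4-dibromo-6-methoxyphenoxy)-3,5-dibromophenol F2. F2 has no acid-sensitive group left, so it can be diazotised in concentrated H2SO4 with nitrosylsulfuric acid without restraint and reduced with H3PO2. This sets out from compound 11 and comes back at compound 15.

Step 9. What is most likely to go wrong is insufficient discrimination between the two alkyl ethers: coordination of the Lewis acid between the methoxy oxygen and the bridging oxygen of ring A could start demethylation before the isopropyl group is fully removed. The fallback gives up the discrimination and uses the symmetry of the skeleton. Compound 13 is dealkylated at both oxygens with BBr3 (CH2Cl2, −78 °C to rt) to 2,2'-oxybis(3,5-dibromophenol) F3, whose two hydroxyls are equivalent. F3 is then methylated once (MeI, 1 equiv, K2CO3, acetone). Either hydroxyl leads to the same product, and unreacted diol and dimethyl ether are separated and recycled. This sets out from compound 13 and comes back at compound 15.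

## Further compounds

F1 | step 4 | (2-methoxy-5-nitrophenyl)boronic acid | COc1ccc([N+](=O)[O-])cc1B(O)O
F2 | step 8 | 2-(3-amino-2,4-dibromo-6-methoxyphenoxy)-3,5-dibromophenol | COc1cc(Br)c(N)c(Br)c1Oc1c(O)cc(Br)cc1Br
F3 | step 9 | 2,2'-oxybis(3,5-dibromophenol) | Oc1cc(Br)cc(Br)c1Oc1c(O)cc(Br)cc1Br
A1 | alternative 1 | 3,5-dibromo-2H-pyran-2-one | O=C1OC=C(Br)C=C1Br
A2 | alternative 1 | 2-[(2,4-dibromo-6-methoxyphenoxy)ethynyl]-4,4,5,5-tetramethyl-1,3,2-dioxaborolane | COc1cc(Br)cc(Br)c1OC#CB1OC(C)(C)C(C)(C)O1
A3 | alternative 1 | 2-[3,5-dibromo-2-(2,4-dibromo-6-methoxyphenoxy)phenyl]-4,4,5,5-tetramethyl-1,3,2-dioxaborolane | COc1cc(Br)cc(Br)c1Oc1c(Br)cc(Br)cc1B2OC(C)(C)C(C)(C)O2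
A4 | alternative 2 | tert-butyl{[(3Z)-3-(2,4-dibromo-6-methoxyphenoxy)-4-methoxybuta-1,3-dien-2-yl]oxy}dimethylsilane | CO/C=C(/C(=C)O[Si](C)(C)C(C)(C)C)Oc1c(OC)cc(Br)cc1Br
A5 | alternative 2 | (E)-2-nitrovinyl phenyl sulfone | O=[N+]([O-])/C=C/S(=O)(=O)c1ccccc1
A6 | alternative 2 | tert-butyl[2-(2,4-dibromo-6-methoxyphenoxy)-4-nitrophenoxy]dimethylsilane | COc1cc(Br)cc(Br)c1Oc1cc([N+](=O)[O-])ccc1O[Si](C)(C)C(C)(C)C
A7 | alternative 3 | 2-chloro-1-methoxy-3,5-dinitrobenzene | COc1cc([N+](=O)[O-])cc([N+](=O)[O-])c1Cl
A8 | alternative 3 | 1,5-dibromo-3-isopropoxy-2-(2-methoxy-4,6-dinitrophenoxy)benzene | COc1cc([N+](=O)[O-])cc([N+](=O)[O-])c1Oc1c(OC(C)C)cc(Br)cc1Br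
A9 | alternative 3 | 4-(2,4-dibromo-6-isopropoxyphenoxy)-5-methoxybenzene-1,3-diamine | COc1cc(N)cc(N)c1Oc1c(OC(C)C)cc(Br)cc1Br
A10 | alternative 3 | 1,5-dibromo-2-(2,4-dibromo-6-methoxyphenoxy)-3-isopropoxybenzene | COc1cc(Br)cc(Br)c1Oc1c(OC(C)C)cc(Br)cc1Br
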